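Assumption: keto ester 1 is taken as a catalogue compound. The ring numbering O1, C2 (aryl), C3 (hydroxymethyl), C4 (aroyl), C5 is also used for the open-chain intermediates.

## Analysis of the target

The target 16 is a monocyclic tetrahydrofuran. C2 carries a 3,4-dimethoxyphenyl group, C3 a hydroxymethyl group, C4 a 3,4,5-trimethoxybenzoyl group, and C5 is an unsubstituted methylene. The three stereocentres are contiguous, (2R,3R,4S) in this numbering: aryl and hydroxymethyl are cis (C2/C3), hydroxymethyl and aroyl are trans (C3/C4). The cis C2/C3 pair is the less stable arrangement. C2 is a benzylic ether carbon para to a methoxy group, so any acid able to ionise C2–O1 would lead to the trans isomer or to a styrene. C4 is α to the ketone and β to O1, so it is epimerisable, with trans to C3 as the favoured side. A C3/C4-cis hydroxy ketone could also be trapped as a fused hemiketal, so strong base at the end is best avoided. The difficulty is to build the cis C2/C3 pair without ever passing through a C2 cation and to close the ring while leaving C2 alone. The plan rests on C5: it bears no substituent, lies between O1 and the enolisable C4, and is at the oxidation level of an acetal carbon. It can therefore be introduced as the methylene of a mixed acetal on the C2 oxygen and joined to C4 by enol silane chemistry.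

## Retrosynthetic reasoning

**16 ⇒ 15 ⇒ 14.** The hydroxymethyl group is traced back to a methyl ester. No ring bond is cut. The ester is wanted earlier because it makes the C3 centre accessible by enolate alkylation and its inductive pull disfavours a cation at C2. The price is that both carbonyls of 14 are reduced to diol 15 and only the benzylic carbinol is reoxidised.

**14 ⇒ 12 (through 13).** The C4–C5 bond is cut. C5 is the only ring carbon with neither substituent nor stereocentre, so cutting here leaves C2 and C3 in an open chain where they can be set by reliable acyclic methods. The polarity is natural: C4 is the α-carbon of an aryl ketone (enol silane 12), and C5 becomes an O1-bound methylene cation 13 generated from a methoxymethyl ether. Cutting O1–C2 instead would require a stereocontrolled C–O bond formation at the ionisable benzylic carbon. Cutting C2–C3 or C3–C4 would force the ring closure to set the difficult cis pair. The forward step has to ionise the acetal at its methoxy end and create only C4.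

**12 ⇒ 11 ⇒ 9 (through 10).** The enol silane comes from ketone 11, which has a single enolisable position. The ketone is in turn masked as the 1,1-disubstituted alkene of 9, because a free ketone would not survive the strongly basic alkylation earlier in the route.

**9 ⇒ 7 + 8.** The aryl–alkenyl bond is cut. This lets the trimethoxyphenyl ring arrive late by cross-coupling of boronic acid 8 with alkenyl bromide 7, so the alkylating agent can be the simple dibromide 3.

**7 ⇒ 5 + 6.** The O1–C5 bond is cut. Chloromethyl methyl ether 6 delivers the future ring carbon C5 at the correct oxidation level in an ordinary protection step.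

**5 ⇒ 2 + 3 (through 4).** The C3–C4 bond is cut. Alkylation of the chelated dianion 4 of hydroxy ester 2 sets C3 anti to the C2 oxygen. After ring closure through that oxygen, this anti relation becomes the cis relation of aryl and ester.

**2 ⇒ 1.** The C2 stereocentre is traced to the prochiral ketone of β-keto ester 1. A catalytic asymmetric hydrogenation has to supply the absolute configuration on which every later centre depends.

## Alternatives that were turned down

**Alternative 1: cyclopropane plus one-carbon aldehyde.**
- Disconnection: O1–C2 and C4–C5 together, leading back to the trans donor–acceptor cyclopropane A2 and formaldehyde A3.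
- Forward key step: Sn(OTf)2 activates the diester of A2, the carbonyl oxygen of A3 opens the ring at the benzylic carbon with inversion, and the malonate carbon closes onto the new oxocarbenium carbon to give A1.
- For: two bonds and the ring form in one convergent step, and the inversion turns the trans cyclopropane into the cis C2/C3 pair.
- Against: the donor is a 3,4-dimethoxyphenyl ring, so the ring-opened zwitterion is long-lived and the stereospecificity can leak. Monomeric A3 is awkward to dose. A1 carries a geminal diester at C4 that must be cut down to one aroyl group (dealkoxycarbonylation, conversion of the ester into an aryl ketone, desilylation). An enantioselective route to the trisubstituted A2 is a project of its own.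
- Comparison: this alternative is stronger in bonds formed per step and in convergence. The chosen route offers stereocentres from well-understood reactions, and C4 emerges from the ring closure already as the aryl ketone, two steps from 16.

**Alternative 2: reductive etherification through a fused lactone.**
- Disconnection: O1–C2 and C2–H, leading back to keto lactone A5.
- Forward key step: BF3·OEt2 and Et3SiH take A5 through its cis-fused hemiketal and oxocarbenium ion, and hydride adds from the convex face to give bicycle A4 with the aryl group on the concave face.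
- For: the ketone α-centre converges because only the cis-fused bicycle can form, and the rigid bicycle fixes the cis C2/C3 relation very reliably. On that point it is at least as strong as the open-chain anti alkylation used here.
- Against: A4 has C4 cis to C3. Opening the lactone with aryllithium A6 risks double addition and gives the C4 epimer A7, which must then be epimerised on the final compound, where the cis isomer can hide as a fused hemiketal. The absolute configuration has to be installed at the enolisable lactone α-carbon of A5 in several steps.
- Comparison: the chosen route forms C4 directly in the trans sense and needs no organometallic addition or base treatment on the finished skeleton.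

**Alternative 3: ring contraction of a vinyl acetal.**
- Disconnection: C2–C3, leading back to the 4,5-dihydro-1,3-dioxepine A9.
- Forward key step: BF3·OEt2 at low temperature cleaves the acetal C–O bond on the enol ether side of A9, and the enolate carbon recombines with the aryl oxocarbenium carbon (a Petasis–Ferrier-type contraction) to give aldehyde A8.
- For: C2 and C3 are set together from one existing centre, and only two steps follow (aldehyde reduction, alkene cleavage). In step count after the key step it equals the chosen route, and it sets more stereocentres in the key step.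
- Against: the cis aldehyde A8 is a kinetic product with an epimerisable α-centre next to a reversible, Lewis-acid-labile benzylic acetal linkage. The styrene side chain can interfere with the cation. The whole absolute configuration hangs on the single allylic centre of A9, for which no simple enantioselective entry exists.
- Comparison: in the chosen route the cis pair is fixed before the ring exists and is not involved in the ring closure, and the only centre formed there is the one whose preferred configuration is the wanted one.

Key step: step 7

## Route

**Step 1**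
Reactants: 1 methyl 3-(3,4-dimethoxyphenyl)-3-oxopropanoate
Product: 2 methyl (3R)-3-(3,4-dimethoxyphenyl)-3-hydroxypropanoate
Conditions: RuCl2[(S)-binap] (0.5 mol %), H2 (50 atm), MeOH, 50 °C
Reagents that add atoms: none
Why: Noyori asymmetric hydrogenation of a β-keto ester; the substrate chelates ruthenium through both carbonyls and hydride is delivered to one ketone face. With the (S)-ligand the R carbinol is expected (the spatial sense that gives (S)-3-hydroxybutanoate from acetoacetate; the descriptor changes because aryl outranks the CH2CO2Me group). This sets ring C2.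

**Step 2**
Reactants: 2 methyl (3R)-3-(3,4-dimethoxyphenyl)-3-hydroxypropanoate; 3 2,3-dibromoprop-1-ene
Product: 5 methyl (2S)-4-bromo-2-[(R)-(3,4-dimethoxyphenyl)(hydroxy)methyl]pent-4-enoate, via dilithium alkoxide enolate 4 (not isolated)
Conditions: LiN(iPr)2 (2.2 equiv), THF, −78 → −20 °C; then 3 (1.5 equiv), DMPU, −78 → −20 °C; AcOH quench at −78 °C
Reagents that add atoms: none
Why: Fráter–Seebach alkylation; dianion 4 is a rigid six-membered lithium chelate and the allylic bromide approaches the enolate face away from the aryl group, giving the anti (2S) product. Only the allylic C–Br bond of 3 is displaced; the alkenyl bromide is inert. This sets ring C3 relative to C2.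

**Step 3**
Reactants: 5 methyl (2S)-4-bromo-2-[(R)-(3,4-dimethoxyphenyl)(hydroxy)methyl]pent-4-enoate; 6 chloromethyl methyl ether
Product: 7 methyl (2S)-4-bromo-2-[(R)-(3,4-dimethoxyphenyl)(methoxymethoxy)methyl]pent-4-enoate
Conditions: 6 (3 equiv), iPr2NEt (5 equiv), CH2Cl2, 0 °C → rt
Reagents that add atoms: none
Why: O-alkylation of the secondary alcohol by the reactive α-chloro ether under a hindered amine base; no stereocentre is touched. The acetal methylene introduced here is the future ring C5.

**Step 4**
Reactants: 7 methyl (2S)-4-bromo-2-[(R)-(3,4-dimethoxyphenyl)(methoxymethoxy)methyl]pent-4-enoate; 8 (3,4,5-trimethoxyphenyl)boronic acid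
Product: 9 methyl (2S)-2-[(R)-(3,4-dimethoxyphenyl)(methoxymethoxy)methyl]-4-(3,4,5-trimethoxyphenyl)pent-4-enoate
Conditions: 8 (1.3 equiv), PdCl2(dppf) (5 mol %), K3PO4 (3 equiv), 1,4-dioxane/H2O (10:1), 70 °C
Reagents that add atoms: none
Why: Suzuki–Miyaura coupling; oxidative addition of zerovalent palladium into the alkenyl C–Br bond, transmetalation and reductive elimination give the 1,1-disubstituted styrene. The phosphate base should leave the methyl ester and the α-stereocentre alone.

**Step 5**
Reactants: 9 methyl (2S)-2-[(R)-(3,4-dimethoxyphenyl)(methoxymethoxy)methyl]-4-(3,4,5-trimethoxyphenyl)pent-4-enoate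
Product: 11 methyl (2S)-2-[(R)-(3,4-dimethoxyphenyl)(methoxymethoxy)methyl]-4-oxo-4-(3,4,5-trimethoxyphenyl)butanoate, via vicinal diol 10 (not isolated)
Conditions: K2OsO4·2H2O (2 mol %), NaIO4 (4 equiv), 2,6-lutidine (2 equiv), 1,4-dioxane/H2O (3:1), rt
Reagents that add atoms: sodium periodate, [Na+].[O-]I(=O)(=O)=O (oxygen passed on by the osmium catalyst); water, O
Why: Lemieux–Johnson oxidation; the 1,1-disubstituted styrene is osmylated to diol 10 and cleaved by periodate in the same flask, while the methoxyarenes, acetal and ester are inert. 2,6-Lutidine suppresses over-oxidation.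

**Step 6**
Reactants: 11 methyl (2S)-2-[(R)-(3,4-dimethoxyphenyl)(methoxymethoxy)methyl]-4-oxo-4-(3,4,5-trimethoxyphenyl)butanoate
Product: 12 methyl (2S,3Z)-4-[(tert-butyldimethylsilyl)oxy]-2-[(R)-(3,4-dimethoxyphenyl)(methoxymethoxy)methyl]-4-(3,4,5-trimethoxyphenyl)but-3-enoate
Conditions: TBSOTf (1.3 equiv), Et3N (2 equiv), CH2Cl2, 0 °C
Reagents that add atoms: tert-butyldimethylsilyl trifluoromethanesulfonate, CC(C)(C)[Si](C)(C)OS(=O)(=O)C(F)(F)F
Why: Soft enolisation of the aryl ketone by silyl triflate and tertiary amine; the ketone has one enolisable position (C4) and is far more acidic than the ester α-position. Aryl alkyl ketones give the Z enol silane (silyloxy cis to the chain) under these conditions.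

**Step 7**
Reactants: 12 methyl (2S,3Z)-4-[(tert-butyldimethylsilyl)oxy]-2-[(R)-(3,4-dimethoxyphenyl)(methoxymethoxy)methyl]-4-(3,4,5-trimethoxyphenyl)but-3-enoate
Product: 14 methyl (2R,3S,4S)-2-(3,4-dimethoxyphenyl)-4-(3,4,5-trimethoxybenzoyl)oxolane-3-carboxylate, via oxocarbenium triflate 13 (not isolated)
Conditions: TMSOTf (1.2 equiv), 2,6-di-tert-butyl-4-methylpyridine (0.3 equiv), CH2Cl2 (0.01 M), −78 °C; then sat. aq NaHCO3
Reagents that add atoms: none
Why: TMSOTf silylates the terminal methoxy oxygen of the acetal, methoxytrimethylsilane leaves, and the O1-bound methylene oxocarbenium ion 13 results. The nucleophilic enol silane carbon C4 attacks the cationic methylene to form C4–C5, and the resulting silyloxycarbenium ion gives up its silyl group to triflate, leaving the ketone. The reaction type is the Mukaiyama aldol-type addition of an enol silane to an acetal-derived oxocarbenium ion, run intramolecularly as in the known Lewis-acid closures of oxygen-tethered enol ethers onto oxocarbenium ions that give 3-acyltetrahydrofurans. The five-membered ring closes in the 5-(enolexo)-endo-trig mode (enol C=C outside the ring, the C5=O1 π bond inside it), which is formally disfavoured but routinely open to oxocarbenium ions. The new stereocentre C4 is controlled by A(1,3) strain in the Z enol silane: C3–H eclipses the enol double bond on the silyloxy side, the ester points outward and the C2–O1 tether delivers C5 to its own face, so the aroyl group ends trans to the ester, which is also the thermodynamically preferred side. C2 and C3 take no part, so the open-chain anti relation appears as 2,3-cis. The step needs ionisation at the methoxy end and not at the benzylic C2–O bond, which is secured by the more accessible terminal oxygen, by the ester-bearing carbon next to C2 that disfavours a benzylic cation, and by −78 °C with a hindered base that keeps triflic acid out. It also needs C-attack at C4 instead of a [3,3] shift, which follows because the silyloxy-bearing carbon is the cationic terminus, and dilution suppresses intermolecular addition.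

**Step 8**
Reactants: 14 methyl (2R,3S,4S)-2-(3,4-dimethoxyphenyl)-4-(3,4,5-trimethoxybenzoyl)oxolane-3-carboxylate
Product: 15 [(2R,3R,4S)-2-(3,4-dimethoxyphenyl)-4-[hydroxy(3,4,5-trimethoxyphenyl)methyl]oxolan-3-yl]methanol (both carbinol epimers)
Conditions: LiAlH4 (3 equiv), THF, −78 → 0 °C; then H2O, aq NaOH (Fieser work-up)
Reagents that add atoms: none
Why: Hydride reduction of the ester to the primary alcohol and of the ketone to a benzylic carbinol; carbonyl addition at low temperature outruns enolisation, so C4 should not epimerise. The new carbinol centre is irrelevant because it is oxidised again in step 9.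

**Step 9**
Reactants: 15 [(2R,3R,4S)-2-(3,4-dimethoxyphenyl)-4-[hydroxy(3,4,5-trimethoxyphenyl)methyl]oxolan-3-yl]methanol
Product: 16 [(3S,4R,5R)-5-(3,4-dimethoxyphenyl)-4-(hydroxymethyl)oxolan-3-yl](3,4,5-trimethoxyphenyl)methanone
Conditions: activated MnO2 (20 equiv), CH2Cl2, rt
Reagents that add atoms: none
Why: Chemoselective benzylic oxidation by MnO2; the secondary carbinol next to the trimethoxyphenyl ring is oxidised and the primary aliphatic alcohol is not. The neutral heterogeneous conditions leave C4 and the benzylic ether C2 alone, and the 3,4-trans hydroxy ketone cannot close to a fused hemiketal.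

## Compound list

1 | methyl 3-(3,4-dimethoxyphenyl)-3-oxopropanoate | COC(=O)CC(=O)c1ccc(OC)c(OC)c1 | starting material
2 | methyl (3R)-3-(3,4-dimethoxyphenyl)-3-hydroxypropanoate | COC(=O)C[C@@H](O)c1ccc(OC)c(OC)c1 | intermediate
3 | 2,3-dibromoprop-1-ene | C=C(Br)CBr | starting material
4 | dilithium alkoxide enolate of 2 (chelated dianion) | [Li+].[Li+].CO/C([O-])=C/[C@@H]([O-])c1ccc(OC)c(OC)c1 | intermediate
5 | methyl (2S)-4-bromo-2-[(R)-(3,4-dimethoxyphenyl)(hydroxy)methyl]pent-4-enoate (anti) | COc1ccc([C@H](O)[C@@H](C(=O)OC)CC(Br)=C)cc1OC | intermediate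
6 | chloromethyl methyl ether | COCCl | starting material
7 | methyl (2S)-4-bromo-2-[(R)-(3,4-dimethoxyphenyl)(methoxymethoxy)methyl]pent-4-enoate | COc1ccc([C@H](OCOC)[C@@H](C(=O)OC)CC(Br)=C)cc1OC | intermediate
8 | (3,4,5-trimethoxyphenyl)boronic acid | COc1cc(B(O)O)cc(OC)c1OC | starting material
9 | methyl (2S)-2-[(R)-(3,4-dimethoxyphenyl)(methoxymethoxy)methyl]-4-(3,4,5-trimethoxyphenyl)pent-4-enoate | COc1ccc([C@H](OCOC)[C@@H](C(=O)OC)CC(=C)c2cc(OC)c(OC)c(OC)c2)cc1OC | intermediate
10 | methyl (2S)-2-[(R)-(3,4-dimethoxyphenyl)(methoxymethoxy)methyl]-4,5-dihydroxy-4-(3,4,5-trimethoxyphenyl)pentanoate (both C4 epimers) | COc1ccc([C@H](OCOC)[C@@H](C(=O)OC)CC(O)(CO)c2cc(OC)c(OC)c(OC)c2)cc1OC | intermediate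
11 | methyl (2S)-2-[(R)-(3,4-dimethoxyphenyl)(methoxymethoxy)methyl]-4-oxo-4-(3,4,5-trimethoxyphenyl)butanoate | COc1ccc([C@H](OCOC)[C@@H](C(=O)OC)CC(=O)c2cc(OC)c(OC)c(OC)c2)cc1OC | intermediate
12 | methyl (2S,3Z)-4-[(tert-butyldimethylsilyl)oxy]-2-[(R)-(3,4-dimethoxyphenyl)(methoxymethoxy)methyl]-4-(3,4,5-trimethoxyphenyl)but-3-enoate | COc1ccc([C@H](OCOC)[C@@H](C(=O)OC)/C=C(\O[Si](C)(C)C(C)(C)C)c2cc(OC)c(OC)c(OC)c2)cc1OC | intermediate
13 | O1-methylene oxocarbenium triflate derived from 12 | COc1ccc([C@H]([O+]=C)[C@@H](C(=O)OC)/C=C(\O[Si](C)(C)C(C)(C)C)c2cc(OC)c(OC)c(OC)c2)cc1OC.[O-]S(=O)(=O)C(F)(F)F | intermediate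
14 | methyl (2R,3S,4S)-2-(3,4-dimethoxyphenyl)-4-(3,4,5-trimethoxybenzoyl)oxolane-3-carboxylate (2,3-cis, 3,4-trans) | COc1ccc([C@@H]2OC[C@@H](C(=O)c3cc(OC)c(OC)c(OC)c3)[C@@H]2C(=O)OC)cc1OC | intermediate
15 | [(2R,3R,4S)-2-(3,4-dimethoxyphenyl)-4-[hydroxy(3,4,5-trimethoxyphenyl)methyl]oxolan-3-yl]methanol (both carbinol epimers) | COc1ccc([C@@H]2OC[C@@H](C(O)c3cc(OC)c(OC)c(OC)c3)[C@@H]2CO)cc1OC | intermediate
16 | [(3S,4R,5R)-5-(3,4-dimethoxyphenyl)-4-(hydroxymethyl)oxolan-3-yl](3,4,5-trimethoxyphenyl)methanone | COc1ccc([C@@H]2OC[C@@H](C(=O)c3cc(OC)c(OC)c(OC)c3)[C@@H]2CO)cc1OC | target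

## Step count and risk

Total step count: 9. Longest linear sequence: 9 steps (1 → 16).

**Step 7 (key step).**
- What may go wrong: the acetal may be lost from C2 as a whole, either by silylation of the inner oxygen or by heterolysis of the C2–O1 bond of ion 13, because the cation left behind is a para-methoxybenzyl cation. This would lead to elimination toward the conjugated ester or to loss of the C2 configuration. Protodesilylation of the enol silane by adventitious triflic acid would simply return 11.
- A partial C3/C4-cis outcome is less serious. Brief exposure of 14 to DBU in CH2Cl2 should move it to the trans side, since only C4–H is acidic enough and ring opening from the C4 enolate would be the reverse of a 5-endo closure.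
- Fallback: the acetal is exchanged for an O,S-acetal that is ionised by alkylation at sulfur, so that no Lewis acid meets the benzylic oxygen. It sets out from 5. Suzuki–Miyaura coupling with 8 under the conditions of step 4 gives the free hydroxy alkene F1. Lemieux–Johnson cleavage as in step 5 gives the hydroxy ketone F2. Dimethyl sulfide and dibenzoyl peroxide in MeCN at 0 °C convert the benzylic hydroxyl into the methylthiomethyl ether F3; the sulfide is installed only now because it would not survive periodate. TBSOTf/Et3N gives the silyl enol ether F4. Methyl triflate with 2,6-di-tert-butyl-4-methylpyridine in CH2Cl2 (−40 → 0 °C) methylates sulfur, dimethyl sulfide departs, and the same ion 13 closes. The route is rejoined at 14.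

**Step 2.**
- What may go wrong: retro-aldol cleavage of the monolithium aldolate before the second deprotonation is complete (the electron-rich aryl aldehyde is a good leaving fragment), dehydrobromination of 3 by excess amide, and incomplete anti selectivity.
- Fallback: the stereocentre is used through a cyclic acetal instead of a dianion. It sets out from 2. Saponification (LiOH, THF/H2O) gives the hydroxy acid F5. Condensation with pivalaldehyde (PPTS cat., 4 Å sieves, CH2Cl2) gives the cis-1,3-dioxan-4-one F6. Its lithium enolate (LiN(iPr)2, THF, −78 °C) is alkylated by 3 trans to the aryl group to give F7. NaOMe in MeOH at 0 °C opens the acetal to the methyl ester. The route is rejoined at 5.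

**Step 1.**
- What may go wrong: insufficient enantioselection, because aryl β-keto esters are differentiated less well than alkyl ones in the binap chelate and the electron-rich ketone is slow, so the temperature needed may erode selectivity.
- Fallback: Noyori–Ikariya transfer hydrogenation, which recognises the aryl ketone itself and not a chelate. It sets out from 1: RuCl[(R,R)-TsDPEN](p-cymene) (1 mol %), HCO2H/Et3N, rt, should give the R alcohol. The route is rejoined at 2; no new compound is made.

**Step 9.**
- What may go wrong: oxidation of the primary alcohol through a transient lactol with the neighbouring carbinol before the benzylic oxidation is complete, or loss of material by adsorption on the large excess of oxide.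
- Fallback: a protecting-group detour. It sets out from 15. TBSCl and imidazole in CH2Cl2 at 0 °C silylate the primary hydroxyl to give the silyl ether F8. Dess–Martin periodinane with NaHCO3 oxidises the remaining carbinol to the keto silyl ether F9. HF·pyridine in THF removes the silyl group without base. The route is rejoined at 16.

## Further compounds

F1 | step 7 | methyl (2S)-2-[(R)-(3,4-dimethoxyphenyl)(hydroxy)methyl]-4-(3,4,5-trimethoxyphenyl)pent-4-enoate | COc1ccc([C@H](O)[C@@H](C(=O)OC)CC(=C)c2cc(OC)c(OC)c(OC)c2)cc1OC
F2 | step 7 | methyl (2S)-2-[(R)-(3,4-dimethoxyphenyl)(hydroxy)methyl]-4-oxo-4-(3,4,5-trimethoxyphenyl)butanoate | COc1ccc([C@H](O)[C@@H](C(=O)OC)CC(=O)c2cc(OC)c(OC)c(OC)c2)cc1OC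
F3 | step 7 | methyl (2S)-2-[(R)-(3,4-dimethoxyphenyl)(methylsulfanylmethoxy)methyl]-4-oxo-4-(3,4,5-trimethoxyphenyl)butanoate | COc1ccc([C@H](OCSC)[C@@H](C(=O)OC)CC(=O)c2cc(OC)c(OC)c(OC)c2)cc1OC
F4 | step 7 | methyl (2S,3Z)-4-[(tert-butyldimethylsilyl)oxy]-2-[(R)-(3,4-dimethoxyphenyl)(methylsulfanylmethoxy)methyl]-4-(3,4,5-trimethoxyphenyl)but-3-enoate | COc1ccc([C@H](OCSC)[C@@H](C(=O)OC)/C=C(\O[Si](C)(C)C(C)(C)C)c2cc(OC)c(OC)c(OC)c2)cc1OC
F5 | step 2 | (3R)-3-(3,4-dimethoxyphenyl)-3-hydroxypropanoic acid | OC(=O)C[C@@H](O)c1ccc(OC)c(OC)c1
F6 | step 2 | (2S,6R)-2-tert-butyl-6-(3,4-dimethoxyphenyl)-1,3-dioxan-4-one (2,6-cis) | CC(C)(C)[C@@H]1OC(=O)C[C@H](c2ccc(OC)c(OC)c2)O1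
F7 | step 2 | (2S,5S,6R)-5-(2-bromoprop-2-en-1-yl)-2-tert-butyl-6-(3,4-dimethoxyphenyl)-1,3-dioxan-4-one (5,6-trans) | CC(C)(C)[C@@H]1OC(=O)[C@@H](CC(Br)=C)[C@H](c2ccc(OC)c(OC)c2)O1
F0 | step 1 | none | none
F8 | step 9 | {(3S,4R,5R)-4-[(tert-butyldimethylsilyl)oxymethyl]-5-(3,4-dimethoxyphenyl)oxolan-3-yl}(3,4,5-trimethoxyphenyl)methanol (both carbinol epimers) | COc1ccc([C@@H]2OC[C@@H](C(O)c3cc(OC)c(OC)c(OC)c3)[C@@H]2CO[Si](C)(C)C(C)(C)C)cc1OC
F9 | step 9 | {(3S,4R,5R)-4-[(tert-butyldimethylsilyl)oxymethyl]-5-(3,4-dimethoxyphenyl)oxolan-3-yl}(3,4,5-trimethoxyphenyl)methanone | COc1ccc([C@@H]2OC[C@@H](C(=O)c3cc(OC)c(OC)c(OC)c3)[C@@H]2CO[Si](C)(C)C(C)(C)C)cc1OC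
A1 | alternative 1 | dimethyl 2,3-cis-2-(3,4-dimethoxyphenyl)-3-[(triisopropylsilyl)oxymethyl]oxolane-4,4-dicarboxylate | COc1ccc([C@@H]2OCC(C(=O)OC)(C(=O)OC)[C@@H]2CO[Si](C(C)C)(C(C)C)C(C)C)cc1OC
A2 | alternative 1 | dimethyl trans-2-(3,4-dimethoxyphenyl)-3-[(triisopropylsilyl)oxymethyl]cyclopropane-1,1-dicarboxylate | COC(=O)C1(C(=O)OC)[C@H](c2ccc(OC)c(OC)c2)[C@H]1CO[Si](C(C)C)(C(C)C)C(C)C
A3 | alternative 1 | formaldehyde | C=O
A4 | alternative 2 | cis-fused 4-(3,4-dimethoxyphenyl)tetrahydro-1H,3H-furo[3,4-c]furan-1-one, aryl on the concave face | COc1ccc([C@@H]2OC[C@@H]3C(=O)OC[C@H]23)cc1OC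
A5 | alternative 2 | 4-(3,4-dimethoxybenzoyl)-3-(hydroxymethyl)oxolan-2-one, configured at the lactone α-carbon, either configuration at the ketone α-carbon | COc1ccc(C(=O)C2COC(=O)[C@H]2CO)cc1OC
A6 | alternative 2 | (3,4,5-trimethoxyphenyl)lithium | [Li]c1cc(OC)c(OC)c(OC)c1
A7 | alternative 2 | [(3R,4R,5R)-5-(3,4-dimethoxyphenyl)-4-(hydroxymethyl)oxolan-3-yl](3,4,5-trimethoxyphenyl)methanone (C4 epimer of 16) | COc1ccc([C@@H]2OC[C@H](C(=O)c3cc(OC)c(OC)c(OC)c3)[C@@H]2CO)cc1OC
A8 | alternative 3 | 2,3-cis-3,4-trans-2-(3,4-dimethoxyphenyl)-4-[1-(3,4,5-trimethoxyphenyl)ethenyl]oxolane-3-carbaldehyde | COc1ccc([C@@H]2OC[C@@H](C(=C)c3cc(OC)c(OC)c(OC)c3)[C@@H]2C=O)cc1OC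
A9 | alternative 3 | 2-(3,4-dimethoxyphenyl)-5-[1-(3,4,5-trimethoxyphenyl)ethenyl]-4,5-dihydro-1,3-dioxepine, configured at C5, either configuration at the acetal carbon | COc1ccc(C2OC[C@@H](C(=C)c3cc(OC)c(OC)c(OC)c3)C=CO2)cc1OC
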